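If you want the excess of two flasks at once, reckon the ratio behind it. Here the free catalyst and the partner turn each substrate into its product, while the racemization catalyst interconverts the two substrates.

| flask | left-handed substrate | right-handed substrate | partner | free catalyst | racemization catalyst | temperature | remark | time |
|---|---|---|---|---|---|---|---|---|
| ochre | 0.10 M | 0.10 M | 2.2 equiv | 6.4 mol% | 1.1 mol% | 90 °C | run made earlier |  |
| grey | 0.10 M | 0.10 M | 2.2 equiv | 8.9 mol% | 1.1 mol% | 102 °C | run made earlier |  |
| blue | 0.10 M | 0.10 M | 2.2 equiv | 14 mol% | 1.1 mol% | 90 °C | run made earlier |  |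
| Wednesday's | 0.10 M | 0.10 M | 2.20 equiv | 4.9 mol% | 1.1 mol% | 110 °C |  | 20 min |
| Monday's | 0.10 M | 0.10 M | 2.20 equiv | 15 mol% | 1.1 mol% | 95 °C |  | 10 min |

| run | time / min | left-handed product / % | right-handed product / % |
|---|---|---|---|
| ochre | 2.50 | 4.8 | 2.4 |
| ochre | 4.00 | 8.2 | 4.2 |
| ochre | 8.00 | 11.2 | 5.1 |
| ochre | 15.0 | 15.6 | 6.2 |
| ochre | 25.0 | 19.3 | 9.3 |
| grey | 0.833 | 3.7 | 1.7 |
| grey | 2.50 | 8.7 | 3.6 |
| grey | 5.00 | 13.7 | 5.1 |
| grey | 8.00 | 15.4 | 6.9 |
| grey | 10.0 | 18.2 | 7.2 |
| blue | 2.50 | 6.9 | 4.8 |
| blue | 6.00 | 16.2 | 6.4 |
| blue | 15.0 | 21.4 | 9.4 |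
| blue | 20.0 | 25.2 | 10.1 |
| blue | 25.0 | 24.9 | 10.4 |

(standard deviation of a reading: 1 percentage point)

- free catalyst is single-handed; left-handed substrate and right-handed substrate are mirror images of each other, charged as a racemate, each of them at the stated concentration
- steps under discussion: partner + free catalyst + right-handed substrate -> free catalyst + right-handed product; 2 free catalyst <-> resting dimer; partner + free catalyst + left-handed substrate -> free catalyst + left-handed product; left-handed substrate + racemization catalyst <-> right-handed substrate + racemization catalyst
- an excess is the difference of the two amounts in percent of their sum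
- an excess is below zero if the other one leads

* which one finishes higher in excess of left-handed product over right-handed product ("neither" within 2 percentage points) (Wednesday's / Monday's / neither)
* excess of left-handed product over right-handed product at the end, Wednesday's
* excess of left-handed product over right-handed product at the end, Monday's

Pooling the last readings of the ochre, blue and grey runs, left-handed product over right-handed product gives 2.32. Call this the product ratio, an apparent selectivity factor. The excess is the ratio less one over the ratio plus one, here 39.8%. The last readings give ratios of 2.08 for ochre and 2.39 for blue, both at 90 °C, and 2.53 for grey at 102 °C, so at a scatter of 1 percentage point per reading I read no temperature trend, and my own reckoning gives both flasks 39.8%.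

The forecast was neither, with 38% for Wednesday's and 39% for Monday's: “These effects roughly cancel”.

The flasks give 36.9% for Wednesday's and 41.8% for Monday's, so Monday's finishes higher. As product ratios these are 2.17 and 2.44, on either side of the 2.32 I read. Moving the ochre run to Wednesday's temperature alone takes its scatter-free excess from 44.0% to 35.6%, while Wednesday's catalyst alone gives 44.7% and Wednesday's time alone 44.5%.

    partner + free catalyst + right-handed substrate → free catalyst + right-handed product (k = 0.450 M⁻² s⁻¹, Ea = 51.0 kJ mol⁻¹)
    2 free catalyst ⇌ resting dimer (K = 310 M⁻¹, k = 0.490 M⁻¹ s⁻¹, Ea = 69.0 kJ mol⁻¹, ΔH = −43.0 kJ mol⁻¹)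
    partner + free catalyst + left-handed substrate → free catalyst + left-handed product (k = 1.10 M⁻² s⁻¹, Ea = 40.0 kJ mol⁻¹)
    left-handed substrate + racemization catalyst ⇌ right-handed substrate + racemization catalyst, rate k4*[racemization catalyst]*[left-handed substrate] forward; the back reaction follows from the equilibrium constant (k = 0.380 M⁻¹ s⁻¹, Ea = 64.0 kJ mol⁻¹)
    (constants at 110 °C)

Wednesday's has not come to rest at 20 min: the two substrates together still stand at 66.8%, and at 200 min at 16.1%. The product added in between comes at a product ratio of 2.05, below the 2.17 already in the flask, and the excess slips to 35.4%. Monday's adds its later product by 100 min at 1.93, below its 2.44, and its excess falls from 41.8% to 35.9%.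

The readings are simulated with made-up constants, noise included.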